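**Strategy.** With quinone numbering C1(=O), C2(OH), C3(pentadecyl), C4(=O), C5(OMe), C6(H), the ring is cut into the three-carbon pieces C1–C2–C3 and C4–C5–C6. The key step exploits two features of this ring: the para carbonyls C1/C4 are a 1,4-dicarbonyl pair, so C1 is used with reversed polarity as a dithiane-masked acyl anion, and C2(OH)/C4(=O) across C3 are a 1,3-dicarbonyl Claisen retron. In one pot the anion of a 2-acyl-1,3-dithiane adds to C6 of methyl 2-methoxyacrylate (C1–C6) and the keto ester closes by Dieckmann condensation (C3–C4). Unmasking of C1 and oxidation then give the hydroxyquinone.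

Key step: step 2

Remark: methyl 2-methoxyacrylate is taken as a purchasable reagent; 7 and 8 are drawn as keto forms (8 should be largely enolised), and their stereocentres arise without control and are erased in step 3.

**Step 1**
Reactants: 1 1,3-dithiane; 2 methyl heptadecanoate
Product: 5 1-(1,3-dithian-2-yl)heptadecan-1-one, via 2-lithio-1,3-dithiane 3 (not isolated), via lithium enolate of the acyl dithiane 4 (not isolated)
Conditions: n-BuLi (2.1 equiv), THF, −30 °C; then 2 (0.5 equiv relative to 1), −40 °C to 0 °C; 1 M HCl work-up
Reagents that add atoms: none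
Why: Acyl substitution of the ester by the Corey–Seebach reagent 2-lithio-1,3-dithiane, in which the second equivalent deprotonates the more acidic 2-acyl dithiane as it forms, so that the product is held as enolate 4 and is protected against a second addition.

**Step 2**
Reactants: 5 1-(1,3-dithian-2-yl)heptadecan-1-one; 6 methyl 2-methoxyacrylate
Product: 8 10-methoxy-8-pentadecyl-1,5-dithiaspiro[5.5]undecane-7,9-dione, via Michael adduct 7 (not isolated)
Conditions: t-BuOK (2.2 equiv), 6 (1.1 equiv), THF, 0 °C to rt; 1 M HCl work-up
Reagents that add atoms: none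
Why: The C–H between the two sulfur atoms and the ketone of 5 is by far the most acidic site, so t-BuOK should give the ketene-dithioacetal enolate, a dithiane-masked acyl anion (Corey–Seebach umpolung), which adds in Michael fashion to the unhindered CH2 terminus of 6 (future C1–C6 bond, intermediate 7). With the dithiane carbon now quaternary, the only enolisable position left on the ketone is the α′-CH2 that carries the pentadecyl chain, whose enolate attacks the ester in a Dieckmann-type Claisen condensation (future C3–C4 bond), and irreversible deprotonation of the resulting 2-alkyl-1,3-dione drives the sequence. The closest known reaction type is the consecutive Michael–Claisen [3+3] annulation of ketones with acrylates to cyclohexane-1,3-diones. The single ring closes in the 6-(enolendo)-exo-trig mode. The two stereocentres of 8 (C8 and C10) form without control and are erased at the aromatisation in step 3. The step needs 1,4- over 1,2-attack and a single addition to 6: the soft, doubly sulfur-stabilised carbanion favours conjugate addition, and the donor methoxy group on 6 together with the use of about one equivalent of 6 should disfavour a second Michael addition of the product enolate.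

**Step 3**
Reactants: 8 10-methoxy-8-pentadecyl-1,5-dithiaspiro[5.5]undecane-7,9-dione
Product: 10 2-hydroxy-5-methoxy-3-pentadecyl-1,4-benzoquinone, via 5-methoxy-3-pentadecylbenzene-1,2,4-triol 9 (not isolated)
Conditions: Hg(ClO4)2·3H2O (2 equiv), CaCO3, THF/H2O, 0 °C to rt; filter; then FeCl3·6H2O (2.5 equiv), rt
Reagents that add atoms: water, O
Why: Thiophilic mercury-assisted hydrolysis of the dithioketal (buffered by CaCO3) should release the C1 ketone, the resulting cyclohexane-1,2,4-trione tautomerises to the aromatic triol 9, and FeCl3 oxidises this hydroxyhydroquinone to the para-quinone (hydroquinone-to-quinone oxidation), the stable tautomer of the hydroxyquinone.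

**Compound list**
1 | 1,3-dithiane | C1CSCSC1 | starting material
2 | methyl heptadecanoate | CCCCCCCCCCCCCCCCC(=O)OC | starting material
3 | 2-lithio-1,3-dithiane | [Li]C1SCCCS1 | intermediate
4 | lithium enolate of 5 (lithium 1-(1,3-dithian-2-ylidene)heptadecan-1-olate) | [Li+].[O-]C(CCCCCCCCCCCCCCCC)=C1SCCCS1 | intermediate
5 | 1-(1,3-dithian-2-yl)heptadecan-1-one | CCCCCCCCCCCCCCCCC(=O)C1SCCCS1 | intermediate
6 | methyl 2-methoxyacrylate (methyl 2-methoxyprop-2-enoate) | C=C(OC)C(=O)OC | starting material
7 | methyl 3-(2-heptadecanoyl-1,3-dithian-2-yl)-2-methoxypropanoate (racemic) | CCCCCCCCCCCCCCCCC(=O)C1(CC(OC)C(=O)OC)SCCCS1 | intermediate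
8 | 10-methoxy-8-pentadecyl-1,5-dithiaspiro[5.5]undecane-7,9-dione (mixture of stereoisomers, enolisable) | CCCCCCCCCCCCCCCC1C(=O)C(OC)CC2(SCCCS2)C1=O | intermediate
9 | 5-methoxy-3-pentadecylbenzene-1,2,4-triol | CCCCCCCCCCCCCCCc1c(O)c(O)cc(OC)c1O | intermediate
10 | 2-hydroxy-5-methoxy-3-pentadecyl-1,4-benzoquinone (2-hydroxy-5-methoxy-3-pentadecylcyclohexa-2,5-diene-1,4-dione) | CCCCCCCCCCCCCCCC1=C(O)C(=O)C=C(OC)C1=O | target

**Step count and risks**
Total step count: 3. Longest linear sequence: 3 steps (1 or 2 → 5 → 8 → 10).

Steps most likely to fail:

1. Step 2. The conjugate addition may stall or revert because the methoxy group lowers the electrophilicity of the acceptor, and the product enolate may add to a second acceptor molecule. The fallback sets out from 5 and comes back to the route at 9. Compound 5 is annulated in the same Michael–Claisen manner with the far more reactive methyl acrylate (t-BuOK, THF) to give 8-pentadecyl-1,5-dithiaspiro[5.5]undecane-7,9-dione F1. Hydrolysis with Hg(ClO4)2 and CaCO3 in aqueous THF gives 3-pentadecylbenzene-1,2,4-triol F2, which is oxidised without isolation by FeCl3 to 2-hydroxy-3-pentadecyl-1,4-benzoquinone F3. Methanol with ZnCl2 then adds at C5, the β-carbon of the enone that is not deactivated by the vinylogous acid, to give 9, which is oxidised to 10 as in step 3.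

2. Step 3. Unmasking may remain incomplete at the hindered dithioketal next to a carbonyl group, and methanol may be lost by β-elimination once the C1 ketone is free. The fallback sets out from 8 and comes back at 9. Chemoselective sulfur oxidation with NaIO4 (1 equiv, MeOH/H2O, 0 °C) gives 10-methoxy-8-pentadecyl-1,5-dithiaspiro[5.5]undecane-7,9-dione 1-oxide F4. This monosulfoxide is hydrolysed under mild acid (aqueous HCl, THF) without a heavy metal to 9, which is oxidised with FeCl3 to 10.

3. Step 1. The basic lithiodithiane may enolise the ester instead of adding to it, leaving the acylation incomplete. The fallback sets out from 2 and comes back at 5. Reduction with DIBAL-H (CH2Cl2, −78 °C) gives heptadecanal F5. Addition of 3 (from 1 and n-BuLi, THF, −78 °C) gives 1-(1,3-dithian-2-yl)heptadecan-1-ol F6. Parikh–Doering oxidation (SO3·pyridine, DMSO, Et3N) then gives 5.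

**Further compounds**
F1 | step 2 | 8-pentadecyl-1,5-dithiaspiro[5.5]undecane-7,9-dione | CCCCCCCCCCCCCCCC1C(=O)CCC2(SCCCS2)C1=O
F2 | step 2 | 3-pentadecylbenzene-1,2,4-triol | CCCCCCCCCCCCCCCc1c(O)c(O)ccc1O
F3 | step 2 | 2-hydroxy-3-pentadecyl-1,4-benzoquinone | CCCCCCCCCCCCCCCC1=C(O)C(=O)C=CC1=O
F4 | step 3 | 10-methoxy-8-pentadecyl-1,5-dithiaspiro[5.5]undecane-7,9-dione 1-oxide (mixture of stereoisomers) | CCCCCCCCCCCCCCCC1C(=O)C(OC)CC2(SCCCS2=O)C1=O
F5 | step 1 | heptadecanal | CCCCCCCCCCCCCCCCC=O
F6 | step 1 | 1-(1,3-dithian-2-yl)heptadecan-1-ol (racemic) | CCCCCCCCCCCCCCCCC(O)C1SCCCS1
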